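The earlier runs and the new flask are simulated for substances that don't exist; noise was put on by code.

Between the green and grey runs the partner charge rises from 40 mM to 63 mM, yet open intermediate at 0.167 d moves from 30% to 29%, a shift smaller than the scatter of 1.5 percentage points. Over that range of partner charge, this reading does not tell the runs apart. The dosing time of 15 min is far shorter than the time to that reading, so its exact length should matter little. The teal run, with half the solid substrate of the green run and less partner, reads 46%; two settings differ there.

Percent is counted on the charge, so it must be multiplied back. Percent times charge, averaged over the green and grey readings at 0.167 d, gives c(open intermediate) = 4.72 mM, and this open load is the quantity to carry. The teal run gives 3.68 mM, more than half of it, so in these readings the load drops by a smaller share than the charge. For the flask, with 16 mM of solid substrate, the reckoning here takes the load as an estimate of the best and gives 29.5%, near 0.167 d.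

| flask | solid substrate | partner | remark | time |
|---|---|---|---|---|
| green | 16 mM | 40 mM (fed, over 15 min) | run made earlier |  |
| grey | 16 mM | 63 mM (fed, over 15 min) | run made earlier |  |
| teal | 8 mM | 28.8 mM (fed, over 15 min) | run made earlier |  |
| flask | 16 mM | 28.8 mM (fed, over 15 min) |  | 15 d |

| run | time / d | open intermediate / % | product / % |
|---|---|---|---|
| green | 0.167 | 30 | 9 |
| green | 0.625 | 11 | 76 |
| green | 3.00 | 0 | 104 |
| green | 15.0 | 2 | 99 |
| grey | 0.167 | 29 | 16 |
| grey | 0.625 | 7 | 89 |
| grey | 3.00 | 1 | 99 |
| grey | 15.0 | 1 | 101 |
| teal | 0.167 | 46 | 14 |
| teal | 0.625 | 14 | 73 |
| teal | 3.00 | 2 | 101 |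
| teal | 15.0 | 0 | 101 |

(readings scatter by 1.5 percentage points)

- time, not beyond 15 d, at which the flask holds most open intermediate
- the amount of open intermediate, in percent of the solid substrate charged, at that time
- the first time at which open intermediate reaches 9.9%, in the same percent

The forecast gives 33% at 0.55 d, with 9.9% reached at 1.4 h: “so the intermediate builds to a broad maximum near 30–35% at about half a day”. Its peak is higher and later than the reckoning here.

The flask gives 33.1% at 0.240 d and reaches 9.9% at 0.602 h.

    solid substrate ⇌ starting material, rate k1*(cs1 - [starting material]) while solid is left; crystals form when [starting material] > cs1 (solubility = 5.60 mM, k = 4.20 × 10⁻⁴ /s)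
    open intermediate + second intermediate → product (k = 0.00300 /M/s)
    partner → second intermediate (k = 4.50 × 10⁻⁵ /s)
    starting material ⇌ open intermediate (K = 1.10, k = 9.90 × 10⁻⁴ /s)

In the flask at 0.184 d, open intermediate falls back 23 times faster than it goes on. The best of the flask is c(open intermediate) = 5.29 mM, against the open load of 4.72 mM. Spread over twice the solid substrate, that concentration gives 16.5%, and the flask with that charge and its other amounts as they are reaches 17.6%.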